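**Plan**

- Cuts: the linoleate C–O bond, the C=CH2 bond (made from a ketone), and the cyclobutane bond between the ring CH2 and the ring CMe2 carbon. That bond is re-opened by inserting NH, which gives a 2,2-dimethylpyrrolidine; this ring is cut at C3–CH(O) (lactam aldol), at N–C(=O) and at the CH–CMe2 bond (nitro-Michael).
- Enabling feature: in the cyclobutane the CH2 and CMe2 carbons carry no functional group, are 1,4-related through the two stereogenic ring CH carbons, and are not stereogenic themselves. An NH bridge therefore gives a five-membered ring from which nitrogen can leave as N2, and the fully substituted carbon supplies a weak C–N bond and a tertiary radical.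
- Forward: ketal of hex-5-en-2-one → E-enal (cross-metathesis) → Michael addition of 2-nitropropane → nitro ester → 5,5-dimethyl lactam → trans aldol/lactonisation with methyl 4-oxobutanoate → LiAlH4 to the pyrrolidine diol → ring contraction to the cyclobutane (the only ring of the target) → primary linoleate, oxidation, methylenation, ketal removal.
- Stereochemistry: the ring carbon bearing the oxobutyl chain comes from the amine-catalysed Michael addition. The neighbouring ring carbon comes from attack of the lactam enolate anti to that chain (trans). Both are spectators in the contraction, and the (Z,Z)-diene arrives with linoleic acid.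

Key step: step 8

Remark on the chemistry: the carbinol carbon created in step 6 (later the C=CH2 carbon) is carried as a mixture of epimers and is written without configuration; it becomes sp2 in step 10.

**Route**

Step 1
Reactants: 1 hex-5-en-2-one
Product: 2 2-(but-3-en-1-yl)-2-methyl-1,3-dioxolane
Conditions: HOCH2CH2OH, TsOH·H2O (cat.), toluene, reflux, Dean–Stark
Reagents that add atoms: ethylene glycol, OCCO
Why: Acid-catalysed ketalisation with azeotropic removal of water masks the methyl ketone as a dioxolane that should survive every basic, reducing and oxidising step up to the last one.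

Step 2
Reactants: 2 2-(but-3-en-1-yl)-2-methyl-1,3-dioxolane; 3 (E)-but-2-enal (crotonaldehyde)
Product: 4 (E)-5-(2-methyl-1,3-dioxolan-2-yl)pent-2-enal
Conditions: 3 (excess), second-generation Hoveyda–Grubbs catalyst RuCl2(H2IMes)(=CH-C6H4-2-OiPr) (2 mol%), CH2Cl2, 40 °C
Reagents that add atoms: none
Why: Olefin cross-metathesis of a terminal alkene with crotonaldehyde is a standard route to (E)-enals, the E isomer being favoured and loss of volatile propene driving the exchange.

Step 3
Reactants: 4 (E)-5-(2-methyl-1,3-dioxolan-2-yl)pent-2-enal; 5 2-nitropropane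
Product: 6 (3R)-4-methyl-3-[2-(2-methyl-1,3-dioxolan-2-yl)ethyl]-4-nitropentanal
Conditions: 5 (4 equiv), (S)-α,α-diphenylprolinol trimethylsilyl ether (10 mol%), LiOAc (10 mol%), CH2Cl2/MeOH, rt
Reagents that add atoms: none
Why: In this iminium-ion activated asymmetric Michael addition the nitronate should attack the β-carbon of the E-iminium ion on the face opposite the diphenyl(silyloxy)methyl group, which sets the (R) centre that becomes the ring carbon bearing the oxobutyl chain and forms the CH–CMe2 bond.

Step 4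
Reactants: 6 (3R)-4-methyl-3-[2-(2-methyl-1,3-dioxolan-2-yl)ethyl]-4-nitropentanal
Product: 8 methyl (3R)-4-methyl-3-[2-(2-methyl-1,3-dioxolan-2-yl)ethyl]-4-nitropentanoate, via nitro acid 7 (not isolated)
Conditions: NaClO2, NaH2PO4, 2-methyl-2-butene, t-BuOH/H2O, 0 °C → rt; then TMSCHN2, MeOH/toluene, 0 °C
Reagents that add atoms: sodium chlorite, [Na+].[O-]Cl=O; trimethylsilyldiazomethane, C[Si](C)(C)C=[N+]=[N-]
Why: Pinnick oxidation is selective for the aldehyde under buffered conditions that spare the dioxolane and the tertiary nitro group, and the diazoalkane methylates the acid without base so that the β-stereocentre is untouched.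

Step 5
Reactants: 8 methyl (3R)-4-methyl-3-[2-(2-methyl-1,3-dioxolan-2-yl)ethyl]-4-nitropentanoate
Product: 10 (4R)-5,5-dimethyl-4-[2-(2-methyl-1,3-dioxolan-2-yl)ethyl]pyrrolidin-2-one, via amino ester 9 (not isolated)
Conditions: H2 (50 atm), Raney Ni, MeOH, 60 °C
Reagents that add atoms: none
Why: Hydrogenation of the tertiary nitro group gives the hindered γ-amino ester, which should close to the five-membered lactam on warming (reductive lactamisation, helped by the gem-dimethyl group).

Step 6
Reactants: 10 (4R)-5,5-dimethyl-4-[2-(2-methyl-1,3-dioxolan-2-yl)ethyl]pyrrolidin-2-one; 11 methyl 4-oxobutanoate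
Product: 13 (3S,4R)-5,5-dimethyl-4-[2-(2-methyl-1,3-dioxolan-2-yl)ethyl]-3-(5-oxooxolan-2-yl)pyrrolidin-2-one, via aldol hydroxy ester 12 (not isolated)
Conditions: n-BuLi (2.1 equiv), THF, −78 → 0 °C; 11, −78 °C → rt; aq. NH4Cl
Reagents that add atoms: none
Why: Aldol addition of the N,C-dilithiated lactam should occur at C3 anti to the C4 side chain (1,2-induction in a five-membered enolate), which sets the 3,4-trans relationship, and the γ-alkoxide then closes onto the methyl ester so that the adduct is trapped as a γ-lactone and cannot revert.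

Step 7
Reactants: 13 (3S,4R)-5,5-dimethyl-4-[2-(2-methyl-1,3-dioxolan-2-yl)ethyl]-3-(5-oxooxolan-2-yl)pyrrolidin-2-one
Product: 14 1-[(3R,4R)-5,5-dimethyl-4-[2-(2-methyl-1,3-dioxolan-2-yl)ethyl]pyrrolidin-3-yl]butane-1,4-diol
Conditions: LiAlH4 (excess), THF, reflux; aq. NaOH work-up
Reagents that add atoms: none
Why: LiAlH4 reduces the secondary lactam to the N–H pyrrolidine and the lactone to the 1,4-diol in one operation without touching the dioxolane or either ring stereocentre.

Step 8
Reactants: 14 1-[(3R,4R)-5,5-dimethyl-4-[2-(2-methyl-1,3-dioxolan-2-yl)ethyl]pyrrolidin-3-yl]butane-1,4-diol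
Product: 17 1-[(1S,2R)-3,3-dimethyl-2-[2-(2-methyl-1,3-dioxolan-2-yl)ethyl]cyclobutyl]butane-1,4-diol, via 1,1-diazene 15 (not isolated), via 1,4-diyl 16 (not isolated)
Conditions: PhI(OH)OTs (2.5 equiv), H2NCO2NH4 (8 equiv), CF3CH2OH, 80 °C
Reagents that add atoms: none
Why: The iodonitrene formed from the trivalent-iodine reagent and ammonia should transfer nitrogen to the secondary amine to give the 1,1-diazene 15, which loses N2 (the weak C–N bond to the fully substituted α-carbon breaking first) to leave the singlet 1,4-diyl 16, and this collapses by C–C coupling. The closest known reaction type is the oxidative nitrogen-deletion ring contraction of N–H pyrrolidines to cyclobutanes through 1,1-diazenes, together with the classical decomposition of diazenes made from N-amino-2,2,5,5-tetraalkylpyrrolidines to tetraalkylcyclobutanes. The four-membered ring closes by radical–radical recombination of the CH2 and CMe2 termini of the diyl, a five-to-four ring contraction by extrusion of the nitrogen atom as N2 and not a polar 4-exo or 4-endo attack. No stereocentre is created, since the coupling carbons are CH2 and CMe2, and the two ring stereocentres (pyrrolidine C3 and C4) are never radical sites, so their trans relationship and absolute configuration from steps 3 and 6 should carry over unchanged. The step needs ring closure to beat β-scission of the diyl and nitrogen transfer to beat oxidation elsewhere: the diyl is born gauche inside the five-membered ring with the gem-dimethyl group favouring closure, both alkenes that scission would give are unconjugated because the side-chain carbon next to the ring is kept at the sp3 carbinol level, the substrate has no alkene, ketone or second amine, and excess ammonium carbamate buffers the TsOH so that the dioxolane survives.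

Step 9
Reactants: 17 1-[(1S,2R)-3,3-dimethyl-2-[2-(2-methyl-1,3-dioxolan-2-yl)ethyl]cyclobutyl]butane-1,4-diol; 18 (9Z,12Z)-octadeca-9,12-dienoic acid (linoleic acid)
Product: 19 4-[(1S,2R)-3,3-dimethyl-2-[2-(2-methyl-1,3-dioxolan-2-yl)ethyl]cyclobutyl]-4-hydroxybutyl (9Z,12Z)-octadeca-9,12-dienoate
Conditions: 18 (1.0 equiv), EDC·HCl, DMAP (10 mol%), CH2Cl2, −20 → 0 °C
Reagents that add atoms: none
Why: Carbodiimide (Steglich) esterification with one equivalent of acid at low temperature should acylate the unhindered primary hydroxyl in preference to the secondary carbinol flanked by the cyclobutane.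

Step 10
Reactants: 19 4-[(1S,2R)-3,3-dimethyl-2-[2-(2-methyl-1,3-dioxolan-2-yl)ethyl]cyclobutyl]-4-hydroxybutyl (9Z,12Z)-octadeca-9,12-dienoate
Product: 20 4-[(1S,2R)-3,3-dimethyl-2-[2-(2-methyl-1,3-dioxolan-2-yl)ethyl]cyclobutyl]-4-oxobutyl (9Z,12Z)-octadeca-9,12-dienoate
Conditions: Dess–Martin periodinane, NaHCO3, CH2Cl2, 0 °C → rt
Reagents that add atoms: none
Why: Dess–Martin oxidation converts the remaining secondary alcohol into the ketone under buffered, non-epimerising conditions that leave the skipped diene, the ester and the dioxolane intact, and it removes the uncontrolled carbinol centre.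

Step 11
Reactants: 20 4-[(1S,2R)-3,3-dimethyl-2-[2-(2-methyl-1,3-dioxolan-2-yl)ethyl]cyclobutyl]-4-oxobutyl (9Z,12Z)-octadeca-9,12-dienoate
Product: 21 4-[(1S,2R)-3,3-dimethyl-2-[2-(2-methyl-1,3-dioxolan-2-yl)ethyl]cyclobutyl]pent-4-en-1-yl (9Z,12Z)-octadeca-9,12-dienoate
Conditions: Ph3PCH3Br, KOt-Bu, THF, 0 °C → rt
Reagents that add atoms: methyltriphenylphosphonium bromide, C[P+](c1ccccc1)(c1ccccc1)c1ccccc1.[Br-]
Why: Wittig methylenation with the non-stabilised ylide is selective for the ketone over the ester and installs the 1,1-disubstituted alkene, and any enolisation at the ring α-carbon should return the more stable trans isomer.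

Step 12
Reactants: 21 4-[(1S,2R)-3,3-dimethyl-2-[2-(2-methyl-1,3-dioxolan-2-yl)ethyl]cyclobutyl]pent-4-en-1-yl (9Z,12Z)-octadeca-9,12-dienoate
Product: 22 4-[(1S,2R)-3,3-dimethyl-2-(3-oxobutyl)cyclobutyl]pent-4-en-1-yl (9Z,12Z)-octadeca-9,12-dienoate (IN0146)
Conditions: PPTS (cat.), acetone/H2O, 50 °C
Reagents that add atoms: water, O
Why: Mild acid-catalysed ketal hydrolysis should release the methyl ketone without isomerising the 1,1-disubstituted alkene or the (Z,Z)-skipped diene and without cleaving the ester.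

**Compound list**

1 | hex-5-en-2-one | CC(=O)CCC=C | starting material
2 | 2-(but-3-en-1-yl)-2-methyl-1,3-dioxolane | C=CCCC1(C)OCCO1 | intermediate
3 | (E)-but-2-enal (crotonaldehyde) | C/C=C/C=O | starting material
4 | (E)-5-(2-methyl-1,3-dioxolan-2-yl)pent-2-enal | O=C/C=C/CCC1(C)OCCO1 | intermediate
5 | 2-nitropropane | CC(C)[N+](=O)[O-] | starting material
6 | (3R)-4-methyl-3-[2-(2-methyl-1,3-dioxolan-2-yl)ethyl]-4-nitropentanal | O=CC[C@@H](CCC1(C)OCCO1)C(C)(C)[N+](=O)[O-] | intermediate
7 | (3R)-4-methyl-3-[2-(2-methyl-1,3-dioxolan-2-yl)ethyl]-4-nitropentanoic acid (nitro acid, not isolated) | OC(=O)C[C@@H](CCC1(C)OCCO1)C(C)(C)[N+](=O)[O-] | intermediate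
8 | methyl (3R)-4-methyl-3-[2-(2-methyl-1,3-dioxolan-2-yl)ethyl]-4-nitropentanoate | COC(=O)C[C@@H](CCC1(C)OCCO1)C(C)(C)[N+](=O)[O-] | intermediate
9 | methyl (3R)-4-amino-4-methyl-3-[2-(2-methyl-1,3-dioxolan-2-yl)ethyl]pentanoate (amino ester, not isolated) | COC(=O)C[C@@H](CCC1(C)OCCO1)C(C)(C)N | intermediate
10 | (4R)-5,5-dimethyl-4-[2-(2-methyl-1,3-dioxolan-2-yl)ethyl]pyrrolidin-2-one | O=C1C[C@@H](CCC2(C)OCCO2)C(C)(C)N1 | intermediate
11 | methyl 4-oxobutanoate | COC(=O)CCC=O | starting material
12 | methyl 4-hydroxy-4-[(3S,4R)-5,5-dimethyl-4-[2-(2-methyl-1,3-dioxolan-2-yl)ethyl]-2-oxopyrrolidin-3-yl]butanoate (aldol hydroxy ester, present as its lithium alkoxide, not isolated; carbinol epimers) | COC(=O)CCC(O)[C@H]1C(=O)NC(C)(C)[C@@H]1CCC2(C)OCCO2 | intermediate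
13 | (3S,4R)-5,5-dimethyl-4-[2-(2-methyl-1,3-dioxolan-2-yl)ethyl]-3-(5-oxooxolan-2-yl)pyrrolidin-2-one (3,4-trans; lactone carbon epimers) | O=C1CCC(O1)[C@H]2C(=O)NC(C)(C)[C@@H]2CCC3(C)OCCO3 | intermediate
14 | 1-[(3R,4R)-5,5-dimethyl-4-[2-(2-methyl-1,3-dioxolan-2-yl)ethyl]pyrrolidin-3-yl]butane-1,4-diol (3,4-trans; carbinol epimers) | OCCCC(O)[C@H]1CNC(C)(C)[C@@H]1CCC2(C)OCCO2 | intermediate
15 | 1,1-diazene (isodiazene) of pyrrolidine 14, N=N on the ring nitrogen (not isolated) | OCCCC(O)[C@H]1C[N+](=[N-])C(C)(C)[C@@H]1CCC2(C)OCCO2 | intermediate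
16 | 1,4-diyl from 15 after loss of N2, radical centres at the former N–CH2 and N–CMe2 carbons (not isolated) | OCCCC(O)[C@@H]([CH2])[C@@H](CCC1(C)OCCO1)[C](C)C | intermediate
17 | 1-[(1S,2R)-3,3-dimethyl-2-[2-(2-methyl-1,3-dioxolan-2-yl)ethyl]cyclobutyl]butane-1,4-diol (1,2-trans; carbinol epimers) | OCCCC(O)[C@H]1CC(C)(C)[C@@H]1CCC2(C)OCCO2 | intermediate
18 | (9Z,12Z)-octadeca-9,12-dienoic acid (linoleic acid) | CCCCC/C=C\C/C=C\CCCCCCCC(=O)O | starting material
19 | 4-[(1S,2R)-3,3-dimethyl-2-[2-(2-methyl-1,3-dioxolan-2-yl)ethyl]cyclobutyl]-4-hydroxybutyl (9Z,12Z)-octadeca-9,12-dienoate (carbinol epimers) | OC(CCCOC(=O)CCCCCCC/C=C\C/C=C\CCCCC)[C@H]1CC(C)(C)[C@@H]1CCC2(C)OCCO2 | intermediate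
20 | 4-[(1S,2R)-3,3-dimethyl-2-[2-(2-methyl-1,3-dioxolan-2-yl)ethyl]cyclobutyl]-4-oxobutyl (9Z,12Z)-octadeca-9,12-dienoate | O=C(CCCOC(=O)CCCCCCC/C=C\C/C=C\CCCCC)[C@H]1CC(C)(C)[C@@H]1CCC2(C)OCCO2 | intermediate
21 | 4-[(1S,2R)-3,3-dimethyl-2-[2-(2-methyl-1,3-dioxolan-2-yl)ethyl]cyclobutyl]pent-4-en-1-yl (9Z,12Z)-octadeca-9,12-dienoate | C=C(CCCOC(=O)CCCCCCC/C=C\C/C=C\CCCCC)[C@H]1CC(C)(C)[C@@H]1CCC2(C)OCCO2 | intermediate
22 | 4-[(1S,2R)-3,3-dimethyl-2-(3-oxobutyl)cyclobutyl]pent-4-en-1-yl (9Z,12Z)-octadeca-9,12-dienoate (IN0146) | C=C(CCCOC(=O)CCCCCCC/C=C\C/C=C\CCCCC)[C@H]1CC(C)(C)[C@@H]1CCC(C)=O | target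

**Step count and risks**

Total step count: 12. Longest linear sequence: 12 steps (1 → 22); compounds 3, 5, 11 and 18 are bought and used directly.

Steps most likely to fail:

1. Step 8. After loss of N2 the 1,4-diyl may cleave its central C–C bond (β-scission to two alkenes) faster than it closes at 80 °C. Before that, the trivalent-iodine oxidant may dehydrogenate the hindered amine or oxidise the free carbinols instead of transferring nitrogen. The fallback sets out from 14 and comes back at 17. It builds the N–N bond stepwise and releases the diazene cold, where closure is favoured over fragmentation, with an oxidant that ignores alcohols. Nitrosation of 14 (t-BuONO, THF, rt) should give 1-[(3R,4R)-5,5-dimethyl-4-[2-(2-methyl-1,3-dioxolan-2-yl)ethyl]-1-nitrosopyrrolidin-3-yl]butane-1,4-diol F1. Reduction (LiAlH4, Et2O, 0 °C → rt) should give the 1-aminopyrrolidine F2. Oxidation of this 1,1-disubstituted hydrazine with yellow HgO (divalent mercury) in Et2O at 0 °C should then give the 1,1-diazene, which loses N2 to 17.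

2. Step 6. Proton transfer from the enolisable aldehyde to the strongly basic dianion, incomplete second deprotonation at C3 and weak facial discrimination may all cut into the aldol. The fallback sets out from 10 and comes back at 14. It replaces the aldol by a Claisen acylation followed by reduction, with the C3 configuration set by equilibration of the acidic 1,3-dicarbonyl position. Silylation of 10 (TMSCl, Et3N, CH2Cl2) should give (4R)-5,5-dimethyl-4-[2-(2-methyl-1,3-dioxolan-2-yl)ethyl]-1-(trimethylsilyl)pyrrolidin-2-one F3. Its mono-enolate (LDA, THF, −78 °C) is acylated with γ-butyrolactone to give, after aqueous work-up, (3S,4R)-3-(4-hydroxybutanoyl)-5,5-dimethyl-4-[2-(2-methyl-1,3-dioxolan-2-yl)ethyl]pyrrolidin-2-one F4. NaBH4 in MeOH at 0 °C should give (3S,4R)-3-(1,4-dihydroxybutyl)-5,5-dimethyl-4-[2-(2-methyl-1,3-dioxolan-2-yl)ethyl]pyrrolidin-2-one F5, and LiAlH4 in THF at reflux reduces the lactam to 14.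

3. Step 3. Addition of the hindered secondary nitronate to the iminium ion may be slow, so that a racemic base-catalysed background addition and catalyst deactivation erode conversion and enantiofacial control. The fallback sets out from 2 and comes back at 10. It moves the asymmetric step to ion-pair (phase-transfer) catalysis on a more electrophilic acceptor.
   - Ozonolysis of 2 (O3, CH2Cl2, −78 °C; PPh3) should give 3-(2-methyl-1,3-dioxolan-2-yl)propanal F6.
   - Knoevenagel condensation with dimethyl malonate (piperidine, AcOH, toluene, Dean–Stark) gives dimethyl 2-[3-(2-methyl-1,3-dioxolan-2-yl)propylidene]propanedioate F7.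
   - Michael addition of 2-nitropropane under a chiral N-spiro binaphthyl quaternary ammonium bromide (Cs2CO3, toluene, 0 °C; catalyst antipode chosen for the R adduct) should give dimethyl 2-[(3R)-2-methyl-5-(2-methyl-1,3-dioxolan-2-yl)-2-nitropentan-3-yl]propanedioate F8.
   - Hydrogenation (H2, Raney Ni, MeOH, 60 °C) closes methyl (4R)-5,5-dimethyl-4-[2-(2-methyl-1,3-dioxolan-2-yl)ethyl]-2-oxopyrrolidine-3-carboxylate F9.
   - Krapcho demethoxycarbonylation (NaCl, wet DMSO, 150 °C) returns 10.

**Further compounds**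

F1 | step 8 | 1-[(3R,4R)-5,5-dimethyl-4-[2-(2-methyl-1,3-dioxolan-2-yl)ethyl]-1-nitrosopyrrolidin-3-yl]butane-1,4-diol | OCCCC(O)[C@H]1CN(N=O)C(C)(C)[C@@H]1CCC2(C)OCCO2
F2 | step 8 | 1-[(3R,4R)-1-amino-5,5-dimethyl-4-[2-(2-methyl-1,3-dioxolan-2-yl)ethyl]pyrrolidin-3-yl]butane-1,4-diol | OCCCC(O)[C@H]1CN(N)C(C)(C)[C@@H]1CCC2(C)OCCO2
F3 | step 6 | (4R)-5,5-dimethyl-4-[2-(2-methyl-1,3-dioxolan-2-yl)ethyl]-1-(trimethylsilyl)pyrrolidin-2-one | O=C1C[C@@H](CCC2(C)OCCO2)C(C)(C)N1[Si](C)(C)C
F4 | step 6 | (3S,4R)-3-(4-hydroxybutanoyl)-5,5-dimethyl-4-[2-(2-methyl-1,3-dioxolan-2-yl)ethyl]pyrrolidin-2-one | OCCCC(=O)[C@H]1C(=O)NC(C)(C)[C@@H]1CCC2(C)OCCO2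
F5 | step 6 | (3S,4R)-3-(1,4-dihydroxybutyl)-5,5-dimethyl-4-[2-(2-methyl-1,3-dioxolan-2-yl)ethyl]pyrrolidin-2-one | OCCCC(O)[C@H]1C(=O)NC(C)(C)[C@@H]1CCC2(C)OCCO2
F6 | step 3 | 3-(2-methyl-1,3-dioxolan-2-yl)propanal | O=CCCC1(C)OCCO1
F7 | step 3 | dimethyl 2-[3-(2-methyl-1,3-dioxolan-2-yl)propylidene]propanedioate | COC(=O)C(=CCCC1(C)OCCO1)C(=O)OC
F8 | step 3 | dimethyl 2-[(3R)-2-methyl-5-(2-methyl-1,3-dioxolan-2-yl)-2-nitropentan-3-yl]propanedioate | COC(=O)C(C(=O)OC)[C@@H](CCC1(C)OCCO1)C(C)(C)[N+](=O)[O-]
F9 | step 3 | methyl (4R)-5,5-dimethyl-4-[2-(2-methyl-1,3-dioxolan-2-yl)ethyl]-2-oxopyrrolidine-3-carboxylate | COC(=O)C1C(=O)NC(C)(C)[C@@H]1CCC2(C)OCCO2
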